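Ring B of the target is a phloroglucinol whose C–H carbons, each between two oxygens, carry rings A and C, and each outer ring has its sulfate oxygen ortho to the inter-ring bond. Each biaryl bond is therefore traced back to an aryl 2-bromobenzoate in which a ring-B oxygen is acylated by a carboxyl carbon placed on the future sulfate carbon. Pd-catalysed intramolecular C–H arylation forges the hindered C–C bond and a six-membered lactone at once; the bridge carbon is later exchanged for oxygen, leaving one free hydroxyl per outer ring. The precursor is the ring-A-bridged benzo[c]chromenone carrying a 3,5-bis(benzyloxy)-2-bromobenzoate on the ring-B oxygen para to the first biaryl bond.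

Key step: step 8

Remark on ring letters: ring B is the central phloroglucinol ring, ring A the outer ring attached first, ring C the outer ring attached in the key step.
Remark on the sulfate form: the target is drawn as the free bis(hydrogen sulfate); 17 and 18 would be handled as disodium salts and are written in the neutral acid form.
Remark on the axes: both biaryl axes of 13–18 are hindered and the target SMILES defines no axial configuration, so these compounds may be mixtures of slowly interconverting rotamers, which are not separated.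

Step 1
Reactants: 1 3,5-bis(benzyloxy)benzoic acid
Product: 2 3,5-bis(benzyloxy)-2-bromobenzoic acid
Conditions: NBS (1.05 equiv), MeCN, 0 °C → rt, dark
Reagents that add atoms: N-bromosuccinimide, O=C1CCC(=O)N1Br
Why: Electrophilic aromatic bromination should take C2, which is ortho to one benzyloxy group and para to the other, because the alternative carbon between the two benzyloxy groups is more hindered, as is usual for 3,5-dialkoxybenzoic acids.

Step 2
Reactants: 3 phloroglucinol; 4 benzyl bromide
Product: 5 5-(benzyloxy)benzene-1,3-diol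
Conditions: 3 (3 equiv), 4 (1 equiv), K2CO3 (1 equiv), DMF, 0 °C → rt; chromatography, 3 recovered
Reagents that add atoms: benzyl bromide (4), BrCc1ccccc1
Why: Williamson etherification with the triol in excess should keep di- and tri-ethers low, and the mono-ether is separable from C-benzylated by-products and unreacted phloroglucinol.

Step 3
Reactants: 5 5-(benzyloxy)benzene-1,3-diol
Product: 6 3-(benzyloxy)-5-[(triisopropylsilyl)oxy]phenol
Conditions: TIPSCl (1.0 equiv), imidazole, DMF, 0 °C; chromatography, 5 recovered
Reagents that add atoms: triisopropylsilyl chloride, CC(C)[Si](Cl)(C(C)C)C(C)C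
Why: Silyl ether formation on one of two equivalent phenols is a statistical mono-protection on cheap material, and it leaves one hydroxyl for the first ester and masks the other so that no free phenoxide can scramble aryl esters in step 5.

Step 4
Reactants: 6 3-(benzyloxy)-5-[(triisopropylsilyl)oxy]phenol; 2 3,5-bis(benzyloxy)-2-bromobenzoic acid
Product: 7 3-(benzyloxy)-5-[(triisopropylsilyl)oxy]phenyl 3,5-bis(benzyloxy)-2-bromobenzoate
Conditions: EDC·HCl, DMAP, CH2Cl2, 0 °C → rt
Reagents that add atoms: none
Why: Steglich esterification is routine for phenols and ortho-substituted benzoic acids and touches neither the silyl ether nor the benzyl ethers.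

Step 5
Reactants: 7 3-(benzyloxy)-5-[(triisopropylsilyl)oxy]phenyl 3,5-bis(benzyloxy)-2-bromobenzoate
Product: 8 1,8,10-tris(benzyloxy)-3-[(triisopropylsilyl)oxy]-6H-benzo[c]chromen-6-one
Conditions: Pd(OAc)2 (10 mol %), PCy3·HBF4 (20 mol %), PivOH (30 mol %), K2CO3 (2 equiv), anhydrous DMA, 110 °C
Reagents that add atoms: none
Why: Ester-tethered Pd-catalysed intramolecular direct C–H arylation (concerted metalation–deprotonation) should close the first lactone, and the bulky silyl ether should steer the ring closure to the ring-B C–H beside the benzyloxy group, so that the masked hydroxyl ends up para to the new biaryl bond.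

Step 6
Reactants: 8 1,8,10-tris(benzyloxy)-3-[(triisopropylsilyl)oxy]-6H-benzo[c]chromen-6-one
Product: 9 1,8,10-tris(benzyloxy)-3-hydroxy-6H-benzo[c]chromen-6-one
Conditions: HF·pyridine, THF/pyridine, 0 °C → rt
Reagents that add atoms: none
Why: Fluoride-mediated desilylation under non-basic conditions frees the phenol without opening the aryl lactone or touching the benzyl ethers.

Step 7
Reactants: 9 1,8,10-tris(benzyloxy)-3-hydroxy-6H-benzo[c]chromen-6-one; 2 3,5-bis(benzyloxy)-2-bromobenzoic acid
Product: 10 1,8,10-tris(benzyloxy)-6-oxo-6H-benzo[c]chromen-3-yl 3,5-bis(benzyloxy)-2-bromobenzoate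
Conditions: EDC·HCl, DMAP, CH2Cl2, rt
Reagents that add atoms: none
Why: Steglich esterification of a phenol flanked by two C–H positions is unhindered, and the mild carbodiimide conditions leave the existing lactone intact.

Step 8
Reactants: 10 1,8,10-tris(benzyloxy)-6-oxo-6H-benzo[c]chromen-3-yl 3,5-bis(benzyloxy)-2-bromobenzoate
Product: 11 pentabenzyl bis-lactone (ring B fused to two 6H-benzo[c]chromen-6-one lactones; rings A and C flank the ring-B carbon bearing the benzyloxy group)
Conditions: Pd(OAc)2 (15 mol %), PCy3·HBF4 (30 mol %), PivOH (30 mol %), K2CO3 (2 equiv), degassed anhydrous DMA, 120 °C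
Reagents that add atoms: none
Why: Oxidative addition of the C–Br bond of 10 to zerovalent palladium (from Pd(OAc)2 and PCy3) gives an arylpalladium bromide (divalent palladium) that the ester tether can deliver only to the ortho positions of ring B; a pivalate ligand removes the ortho hydrogen by concerted metalation–deprotonation and the diarylpalladium species reductively eliminates the biaryl bond. The closest known reaction is the ester-tethered intramolecular direct arylation of aryl 2-bromobenzoates to 6H-benzo[c]chromen-6-ones, which is established for biaryls with four ortho substituents. The six-membered lactone is closed by C–C bond formation between the two carbons ortho to the ester, through a seven-membered diarylpalladium ring that contracts on reductive elimination. No stereocentre is created, and the new axis is bridged, so no axial configuration is set or needed. The bromide fixes the carbon on ring C; on ring B both C–H positions ortho to the ester oxygen can react, and 11 is written for closure beside the benzyloxy group, but closure at the other site gives an isomeric bis-lactone that becomes the same compound 14 after steps 9 and 10, so site selectivity is not required. Because the partners are tied together, a biaryl bond that would resist intermolecular coupling forms as a cyclisation, and the lactone carbonyl ends up on the carbon that will bear the sulfate oxygen.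

Step 9
Reactants: 11 pentabenzyl bis-lactone
Product: 13 4,6-bis[2-acetyl-4,6-bis(benzyloxy)phenyl]-5-(benzyloxy)benzene-1,3-diol, via bis(Weinreb amide) diphenol 12 (not isolated)
Conditions: MeNH(OMe)·HCl (5 equiv), i-PrMgCl (10 equiv), THF, −20 → 0 °C; then MeMgBr (excess), 0 °C → rt; aq NH4Cl; crude product used directly
Reagents that add atoms: N,O-dimethylhydroxylamine hydrochloride, CNOC.Cl (its atoms stay only in 12); methylmagnesium bromide, C[Mg]Br
Why: Aminolysis of the two aryl lactones by the magnesium amide followed by Grignard addition is a Weinreb ketone synthesis, in which the chelated tetrahedral intermediate stops at the methyl ketone and so avoids the double addition that direct attack of a methyl organometallic on the lactones would risk.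

Step 10
Reactants: 13 4,6-bis[2-acetyl-4,6-bis(benzyloxy)phenyl]-5-(benzyloxy)benzene-1,3-diol; 4 benzyl bromide
Product: 14 2,4-bis[2-acetyl-4,6-bis(benzyloxy)phenyl]-1,3,5-tris(benzyloxy)benzene
Conditions: 4 (3 equiv), K2CO3, DMF, 50 °C
Reagents that add atoms: benzyl bromide (4), BrCc1ccccc1
Why: Williamson etherification under carbonate alkylates the phenoxides (any lactol form of 13 opens to the phenoxide in base) far faster than the methyl ketone enolates, and it makes all three ring-B oxygens alike so that either site of closure in step 8 leads to this one compound.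

Step 11
Reactants: 14 2,4-bis[2-acetyl-4,6-bis(benzyloxy)phenyl]-1,3,5-tris(benzyloxy)benzene
Product: 16 2,4-bis[4,6-bis(benzyloxy)-2-hydroxyphenyl]-1,3,5-tris(benzyloxy)benzene, via bis(aryl acetate) 15 (not isolated)
Conditions: mCPBA (5 equiv), TFA (cat.), CH2Cl2, 0 °C → rt; then K2CO3, MeOH/THF, rt
Reagents that add atoms: 3-chloroperoxybenzoic acid, OOC(=O)c1cccc(Cl)c1
Why: In the Baeyer–Villiger oxidation of an aryl methyl ketone the ortho-substituted aryl group migrates in preference to methyl, and transesterification of the resulting aryl acetates with methanol then frees exactly one hydroxyl on each outer ring.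

Step 12
Reactants: 16 2,4-bis[4,6-bis(benzyloxy)-2-hydroxyphenyl]-1,3,5-tris(benzyloxy)benzene
Product: 17 2,4-bis[4,6-bis(benzyloxy)-2-(sulfooxy)phenyl]-1,3,5-tris(benzyloxy)benzene
Conditions: SO3·pyridine (10 equiv), pyridine, 50 °C; exchange to the disodium salt
Reagents that add atoms: sulfur trioxide–pyridine complex, [O-]S(=O)(=O)[n+]1ccccc1
Why: O-Sulfation of phenols with the sulfur trioxide–pyridine complex is standard, and the two free hydroxyls are the only unprotected oxygens, so the sulfates can go nowhere else.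

Step 13
Reactants: 17 2,4-bis[4,6-bis(benzyloxy)-2-(sulfooxy)phenyl]-1,3,5-tris(benzyloxy)benzene
Product: 18 2,4-bis[2,4-dihydroxy-6-(sulfooxy)phenyl]benzene-1,3,5-triol (CNP0320583.0)
Conditions: H2 (1 atm), 10% Pd/C, MeOH/THF/H2O, rt, near-neutral pH; filtration and size-exclusion chromatography under argon
Reagents that add atoms: none
Why: Catalytic hydrogenolysis removes all seven benzyl ethers, while aryl sulfate monoester salts are inert to Pd/C and hydrogen and stable at neutral pH.

Compound list
1 | 3,5-bis(benzyloxy)benzoic acid | OC(=O)c1cc(OCc2ccccc2)cc(OCc2ccccc2)c1 | starting material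
2 | 3,5-bis(benzyloxy)-2-bromobenzoic acid | OC(=O)c1cc(OCc2ccccc2)cc(OCc2ccccc2)c1Br | intermediate
3 | phloroglucinol | Oc1cc(O)cc(O)c1 | starting material
4 | benzyl bromide | BrCc1ccccc1 | starting material
5 | 5-(benzyloxy)benzene-1,3-diol | Oc1cc(O)cc(OCc2ccccc2)c1 | intermediate
6 | 3-(benzyloxy)-5-[(triisopropylsilyl)oxy]phenol | Oc1cc(OCc2ccccc2)cc(O[Si](C(C)C)(C(C)C)C(C)C)c1 | intermediate
7 | 3-(benzyloxy)-5-[(triisopropylsilyl)oxy]phenyl 3,5-bis(benzyloxy)-2-bromobenzoate | O=C(Oc1cc(OCc2ccccc2)cc(O[Si](C(C)C)(C(C)C)C(C)C)c1)c1cc(OCc2ccccc2)cc(OCc2ccccc2)c1Br | intermediate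
8 | 1,8,10-tris(benzyloxy)-3-[(triisopropylsilyl)oxy]-6H-benzo[c]chromen-6-one | O=C1Oc2cc(O[Si](C(C)C)(C(C)C)C(C)C)cc(OCc3ccccc3)c2-c2c1cc(OCc1ccccc1)cc2OCc1ccccc1 | intermediate
9 | 1,8,10-tris(benzyloxy)-3-hydroxy-6H-benzo[c]chromen-6-one | O=C1Oc2cc(O)cc(OCc3ccccc3)c2-c2c1cc(OCc1ccccc1)cc2OCc1ccccc1 | intermediate
10 | 1,8,10-tris(benzyloxy)-6-oxo-6H-benzo[c]chromen-3-yl 3,5-bis(benzyloxy)-2-bromobenzoate | O=C1Oc2cc(OC(=O)c3cc(OCc4ccccc4)cc(OCc4ccccc4)c3Br)cc(OCc3ccccc3)c2-c2c1cc(OCc1ccccc1)cc2OCc1ccccc1 | intermediate
11 | pentabenzyl bis-lactone (doubly lactone-bridged terphenyl) | O=C1Oc2cc3OC(=O)c4cc(OCc5ccccc5)cc(OCc5ccccc5)c4-c3c(OCc3ccccc3)c2-c2c1cc(OCc1ccccc1)cc2OCc1ccccc1 | intermediate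
12 | 4,6-bis{4,6-bis(benzyloxy)-2-[methoxy(methyl)carbamoyl]phenyl}-5-(benzyloxy)benzene-1,3-diol | CON(C)C(=O)c1cc(OCc2ccccc2)cc(OCc2ccccc2)c1-c1c(O)cc(O)c(-c2c(OCc3ccccc3)cc(OCc3ccccc3)cc2C(=O)N(C)OC)c1OCc1ccccc1 | intermediate (not isolated)
13 | 4,6-bis[2-acetyl-4,6-bis(benzyloxy)phenyl]-5-(benzyloxy)benzene-1,3-diol | CC(=O)c1cc(OCc2ccccc2)cc(OCc2ccccc2)c1-c1c(O)cc(O)c(-c2c(OCc3ccccc3)cc(OCc3ccccc3)cc2C(C)=O)c1OCc1ccccc1 | intermediate
14 | 2,4-bis[2-acetyl-4,6-bis(benzyloxy)phenyl]-1,3,5-tris(benzyloxy)benzene | CC(=O)c1cc(OCc2ccccc2)cc(OCc2ccccc2)c1-c1c(OCc2ccccc2)cc(OCc2ccccc2)c(-c2c(OCc3ccccc3)cc(OCc3ccccc3)cc2C(C)=O)c1OCc1ccccc1 | intermediate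
15 | 2,4-bis[2-acetoxy-4,6-bis(benzyloxy)phenyl]-1,3,5-tris(benzyloxy)benzene | CC(=O)Oc1cc(OCc2ccccc2)cc(OCc2ccccc2)c1-c1c(OCc2ccccc2)cc(OCc2ccccc2)c(-c2c(OCc3ccccc3)cc(OCc3ccccc3)cc2OC(C)=O)c1OCc1ccccc1 | intermediate (not isolated)
16 | 2,4-bis[4,6-bis(benzyloxy)-2-hydroxyphenyl]-1,3,5-tris(benzyloxy)benzene | Oc1cc(OCc2ccccc2)cc(OCc2ccccc2)c1-c1c(OCc2ccccc2)cc(OCc2ccccc2)c(-c2c(OCc3ccccc3)cc(OCc3ccccc3)cc2O)c1OCc1ccccc1 | intermediate
17 | 2,4-bis[4,6-bis(benzyloxy)-2-(sulfooxy)phenyl]-1,3,5-tris(benzyloxy)benzene | OS(=O)(=O)Oc1cc(OCc2ccccc2)cc(OCc2ccccc2)c1-c1c(OCc2ccccc2)cc(OCc2ccccc2)c(-c2c(OCc3ccccc3)cc(OCc3ccccc3)cc2OS(=O)(=O)O)c1OCc1ccccc1 | intermediate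
18 | 2,4-bis[2,4-dihydroxy-6-(sulfooxy)phenyl]benzene-1,3,5-triol (CNP0320583.0) | O=S(=O)(O)Oc1cc(O)cc(O)c1-c1c(O)cc(O)c(-c2c(O)cc(O)cc2OS(=O)(=O)O)c1O | target

Total step count: 13.
Longest linear sequence: 12 steps (from 3 through steps 2–13 to 18).

Steps most likely to fail

Step 8. The second ring closure may be slow, because the aryl ester prefers the rotamer that holds the two rings apart and the reacting C–H lies between two oxygens on a crowded ring. Hydrodebromination of the aryl bromide or scission of the aryl ester could then win. Fallback, an intermolecular Suzuki–Miyaura coupling followed by lactonisation: setting out from 9, iodination ortho to the free hydroxyl (NIS, CH2Cl2, 0 °C) would give 1,8,10-tris(benzyloxy)-3-hydroxy-2-iodo-6H-benzo[c]chromen-6-one F1; the other ortho iodide would serve equally, since both series merge at 14. Acid 2 would be methylated (MeI, K2CO3, DMF) to methyl 3,5-bis(benzyloxy)-2-bromobenzoate F2 and converted by Miyaura borylation (B2pin2, Pd(dppf)Cl2, KOAc, dioxane, 90 °C) into methyl 3,5-bis(benzyloxy)-2-(4,4,5,5-tetramethyl-1,3,2-dioxaborolan-2-yl)benzoate F3. Coupling of F1 with F3 (Pd(OAc)2, SPhos, K3PO4, toluene/H2O, 100 °C) should give the ortho-hydroxy biaryl methyl ester F4, which lactonises on its own or with catalytic TsOH to 11, where the route is rejoined.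

Step 11. Aryl migration may be sluggish, because both benzyloxy groups of the migrating ring are meta to the migrating carbon, and the peracid could meanwhile oxidise the electron-rich ring B. Fallback, a Hock rearrangement instead of a peracid oxidation: setting out from 14, addition of MeLi (THF, −78 → 0 °C) would give the bis(tertiary carbinol) 2,4-bis[4,6-bis(benzyloxy)-2-(2-hydroxypropan-2-yl)phenyl]-1,3,5-tris(benzyloxy)benzene F5. Treatment with concentrated H2O2 and BF3·OEt2 (CH2Cl2, 0 °C, large excess of peroxide to outrun trapping of the benzylic cation by a neighbouring ether oxygen) should form the tertiary hydroperoxides, which rearrange with aryl migration and loss of acetone to 16, where the route is rejoined.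

Step 12. Sulfation of two hindered phenols next to the biaryl axes may stay incomplete, and sulfate may be lost by acid-catalysed hydrolysis during isolation or in the following hydrogenolysis. Fallback, protected sulfate diesters: setting out from 16, 2,2,2-trichloroethyl chlorosulfate with DMAP and Et3N (THF, 0 °C → rt) would give the neutral, chromatographable bis(2,2,2-trichloroethyl sulfate) F6. Transfer hydrogenolysis (10% Pd/C, HCO2NH4, MeOH, rt) should remove the trichloroethyl groups and all benzyl ethers together and give 18 as its ammonium salt, so the route is rejoined at 18.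

Further compounds
F1 | step 8 | 1,8,10-tris(benzyloxy)-3-hydroxy-2-iodo-6H-benzo[c]chromen-6-one | O=C1Oc2cc(O)c(I)c(OCc3ccccc3)c2-c2c1cc(OCc1ccccc1)cc2OCc1ccccc1
F2 | step 8 | methyl 3,5-bis(benzyloxy)-2-bromobenzoate | COC(=O)c1cc(OCc2ccccc2)cc(OCc2ccccc2)c1Br
F3 | step 8 | methyl 3,5-bis(benzyloxy)-2-(4,4,5,5-tetramethyl-1,3,2-dioxaborolan-2-yl)benzoate | COC(=O)c1cc(OCc2ccccc2)cc(OCc2ccccc2)c1B1OC(C)(C)C(C)(C)O1
F4 | step 8 | methyl 2-[1,8,10-tris(benzyloxy)-3-hydroxy-6-oxo-6H-benzo[c]chromen-2-yl]-3,5-bis(benzyloxy)benzoate | O=C1Oc2cc(O)c(-c3c(OCc4ccccc4)cc(OCc4ccccc4)cc3C(=O)OC)c(OCc3ccccc3)c2-c2c1cc(OCc1ccccc1)cc2OCc1ccccc1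
F5 | step 11 | 2,4-bis[4,6-bis(benzyloxy)-2-(2-hydroxypropan-2-yl)phenyl]-1,3,5-tris(benzyloxy)benzene | CC(C)(O)c1cc(OCc2ccccc2)cc(OCc2ccccc2)c1-c1c(OCc2ccccc2)cc(OCc2ccccc2)c(-c2c(OCc3ccccc3)cc(OCc3ccccc3)cc2C(C)(C)O)c1OCc1ccccc1
F6 | step 12 | 2,4-bis{4,6-bis(benzyloxy)-2-[(2,2,2-trichloroethoxy)sulfonyloxy]phenyl}-1,3,5-tris(benzyloxy)benzene | ClC(Cl)(Cl)COS(=O)(=O)Oc1cc(OCc2ccccc2)cc(OCc2ccccc2)c1-c1c(OCc2ccccc2)cc(OCc2ccccc2)c(-c2c(OCc3ccccc3)cc(OCc3ccccc3)cc2OS(=O)(=O)OCC(Cl)(Cl)Cl)c1OCc1ccccc1
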